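The north-east run held 13 mM of starting material and the west run 30 mM, both with 0.081 mol% of enzyme, so [enzyme] rose with [starting material].

the same everywhere: enzyme 0.081 mol%

| charge | starting material | remark |
|---|---|---|
| north-east | 13 mM | run made earlier |
| west | 30 mM | run made earlier |
| flask | 20 mM |  |

| run | time / min | product / % | starting material / % |
|---|---|---|---|
| north-east | 0.250 | 4.1 | 95.8 |
| north-east | 0.500 | 7.6 | 91.6 |
| north-east | 1.33 | 20.1 | 79.4 |
| north-east | 3.00 | 41.9 | 57.7 |
| west | 0.833 | 13.4 | 86.5 |
| west | 1.50 | 23.6 | 76.2 |
| west | 2.50 | 38.6 | 61.4 |
| west | 3.00 | 45.4 | 54.8 |

(readings scatter by 0.3 percentage points)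

1. factor on the rate of making product when 20% of the starting material are converted if enzyme is charged twice over
2. factor on the rate when 20% of the starting material are converted if enzyme is charged at 0.015 mol% instead

Carry one quantity: the order in enzyme, n, the logarithm of the rate factor divided by the logarithm of the charge factor. Dividing one rate by another makes time drop out.

Start with the bracket. As a ceiling, take n = 1, where rate follows charge: 2 on doubling, 0.185 at 0.015 mol%. As a floor, take n = 0.5, for enzyme idling mostly as inactive pairs: 1.41 and 0.430.

Now tighten it by hand. Product at 3.00 min stands in the ratio 1.08 between the west and north-east runs, which reads as a sum of orders of 1.10. Within the west run, the first and last rates give an order in starting material of 0.355, if active enzyme stays constant. My reading is therefore n = 0.741, which gives 1.67 and 0.287.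

The forecast gives 2, on the ceiling, and 0.17, beyond it: "I expect roughly first order in enzyme, with wide ranges."

The flask gives 1.52 and 0.319, both inside the bracket.

    starting material + enzyme → product + enzyme, rate k1*[starting material]*[enzyme]/(1 + ([starting material]/Km1)) (14.0 mM, k = 1100 M⁻¹ s⁻¹)
    2 enzyme ⇌ resting dimer, settled at all times (K = 1.30 × 10⁵ M⁻¹)

The order n, which the earlier runs read as 0.741, works back from the factors of the flask to 0.604 on doubling and 0.677 at 0.015 mol%. At 20% conversion in the flask, the resting dimer, the catalyst's resting state at this charge, holds 61.7% of the catalyst against 38.3% as enzyme, while at the same conversion with 0.015 mol% it holds 34.0% against 66.0%.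

The runs are simulated with made-up constants, noise included.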